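**The task.** Two questions about this flask: when target peaks within the time limit, and how high.

- larch: starting material 0.10 M; first nucleophile 0.25 M; second nucleophile 0.060 M; run made earlier
- flask: starting material 0.10 M; first nucleophile 0.500 M; second nucleophile 0.0600 M; time 8.0 d

- larch (time / h: target / %): 1.00: 1.8; 3.00: 1.7; 5.00: 2.6; 8.00: 4.8; 12.0: 6.7; 15.0: 6.6; 20.0: 9.4

(each reading ± 1 percentage point)



- the best time, 8.0 d at the latest, for target
- the amount of target, in percent of the starting material charged, at that time

**Time ladder.** My fastest rung is an assumption of my own: second nucleophile ties up starting material one to one, well before target builds. So reckon with what that leaves free: the free share f, the part of the starting material charged that the charge of second nucleophile cannot tie up, 40.0 %.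

The next rung is the pace. The larch run reads about 0.00470 h⁻¹ of the charge over its 20.0 h. First nucleophile stands in excess, so I treat it as pseudo-first-order and take the pace in this flask as twice that of larch.

At that steady pace I reckon 1.77 d to fill f and 4.43 d for the whole charge, and the limit of 8.0 d is the top rung. I commit to a peak near 1.77 d, with target near 40.0 %.

**Forecast.** The forecast says 6 d and 50 %, reasoning “If each target takes up one second nucleophile”. My reckoning differs: it sets second nucleophile against target.

**Result.** Target in this flask peaks at 2.29 d with 19.4 %, and the scheme is:

    starting material ⇌ intermediate (K = 0.130, k = 0.260 h⁻¹)
    first nucleophile + intermediate → target (k = 0.380 M⁻¹ h⁻¹)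
    second nucleophile + intermediate → other capture product (k = 8.40 M⁻¹ h⁻¹)
    first nucleophile + target → over-reaction product (k = 0.0260 M⁻¹ h⁻¹)
    intermediate → side product (k = 0.00680 h⁻¹)
    target ⇌ isomer of the product (K = 0.380, k = 0.130 h⁻¹)

**Free share.** At that peak in this flask, second nucleophile still stands at 18.5 % of its charge and other capture product at 48.9 %, so the tie-up I assumed complete has not finished at that time, and f of 40.0 % is not a share reached there. A neighbour flask charged with 0.40 M of starting material has f of 85.0 %. At 8.00 d its second nucleophile stands at 0 % and its other capture product at 15.0 %, and its best target is 31.0 %.

All runs were computed with constants of no real substance; scatter was added.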